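# Proposed total synthesis of CNP0159589.3

Atom numbers follow the order of the atoms in the SMILES string of the target (C1–C2 ethyl, C3=C4, C5, C6, C7, O8, C9, C10, C11, C12=C13, C14, C15, C16, C17, ester C18–C21, C22, C23, C24, N25, C26, C27).

## Analysis of the target

The target is a pentacyclic amino ester. Ring A is a 6-ethyl-3,4-dihydro-2H-pyran (O8, enol ether C3=C4) spiro-fused at C6. Ring B is the ester-bearing cyclopentane (C13, C14, C17, C22, C23), ring C a cyclopentene (C12=C13, C14, C15, C16), ring D a cycloheptene and ring E an N-methylpiperidine. Rings D and E together form an 8-azabicyclo[4.3.1]decene with bridgeheads C23 and C9 and the one-carbon bridge C6, and rings B, C and D meet at the sp2 carbon C13.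

There are five stereocentres (C6, C9, C14, C17, C23). C6 and C23 are adjacent quaternary carbons. C9 can have only one configuration once C6 and the nitrogen bridge span C23 and C9. On ring B the ester, C15 and C6 lie on one face and H14, H17 and C24 on the other. At C6 the methylene C5 sits over the piperidine and the oxymethylene C7 over the cycloheptene.

The sensitive groups are the acid-labile enol ether, the basic tertiary amine, and the tetrasubstituted C12=C13 alkene, which must not migrate. The methyl ester sits on an epimerisable carbon and on the more crowded face of ring B, so it is probably the less stable epimer.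

The hard points are the vicinal quaternary pair, the absolute configuration of C23 (all four substituents are carbon), the bridged bicycle and the late control of C17.

The strategy rests on one feature. C23 is a ring-B carbon next to C13 and carries two one-carbon arms, C24 and C6. A cyclopentanone whose quaternary α-carbon bears two differentiated oxymethyl groups is what a one-carbon enlargement of a cyclobutanol onto an oxirane carbon delivers. The two arms then grow into rings E and D.

## Retrosynthetic reasoning

**C17.** The ester is expected to be the less stable epimer, so it is set last. 44 is traced to its C17 epimer 42; the forward step is a kinetic protonation of the ester enolate 43 from the open face of ring B. Nothing basic follows it.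

**Ring A.** The enol ether is cut at O8–C3 (hemiketal dehydration of hydroxy ketone 41), then at C4=C5 (olefination of aldehyde 38 with phosphonate 39), then at C6–C7 (aldol of aldehyde 37 with a one-carbon aldehyde electrophile). C7 is attached last on purpose. An electrophile should approach the exocyclic enolate at C6 from the cycloheptene side, which is where C7 lies in the target. The smallest possible electrophile is also the best choice for building a quaternary carbon next to quaternary C23.

**C5–C6.** Aldehyde 37 comes from the bridging ketone 35 by one-carbon homologation. The ketone is what ring-E formation leaves at C6, so no extra redox step is spent.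

**Ring E.** Cutting C9–C27 and N25–C27 of 35 is a Mannich disconnection to ketone 33. C9 is the only enolisable position of 33 and the amine is already tethered through C24, so the closure is the second half of a double Mannich piperidone synthesis. It also sets C9.

**Nitrogen and the C24 arm.** 33 goes back through reductive amination of aldehyde 30 to the diol ester 29, obtained by methanolysis of lactone 28. The lactone oxygen is the C24 oxygen, so C24 is released exactly when it is needed.

**Ring D and C16.** In 28 the C16 methylene is traced to the enone carbonyl of 26 through dithiolane 27. This carbonyl is the price of the aldol closure of ring C and has no place in the target. Ring D is cut at C9=C10 (ring-closing metathesis, then saturation) and at C6–C9 (vinyl addition to aldehyde 23). This uses the C6 arm as the ring-D anchor and an allyl group on C12 as the other terminus.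

**Ring C.** Enone 21 is opened at C12=C13 to the 1,4-diketone 20 (aldol condensation onto the C13 ketone). 20 comes by hydration of alkyne 19, and 19 by alkylation of C14 of keto lactone 13 with bromide 17. The bromide carries C15, C16, C12, C11 and C10.

**Lactone 13 as control element.** The ring expansion cannot control C17, and C14 must be set relative to C23, whose two arms are sterically similar. Tying the C24 oxygen to the carboxyl as a bridged lactone solves both. Only one C17 configuration can lactonise, and the bridge blocks one face of ring B, so C15 enters on the face of the C6 arm. 13 is traced through acid 11 to keto ester 10.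

**Key disconnection.** 10 is cut at C22–C23: the cyclopentanone is a cyclobutanol (9) enlarged by one carbon, with the migrating methylene ending on the oxirane carbon. The forward step must open the oxirane at its tertiary carbon with inversion and keep the two arms distinct (free hydroxyl on C24, silyl ether on C6).

**Precursor.** 9 comes from diol 7 by Sharpless asymmetric epoxidation (8) and silylation. 7 comes from the silyl ether 6, and 6 from the union of 2 (from 1) with keto ester 3. Bromide 17 comes from 14 and 15 via 16.

## Alternatives that were turned down

**Alternative 1:** Rings B and C are disconnected together at C13–C14 and C12–C16. In the forward step a nickel catalyst couples a C12–C13 alkyne with a tethered C14–C15 enoate, and the alkenylnickel then acylates onto an ester carbon that becomes C16. This gives the bicyclo[3.3.0]octenone A1, which has geminal diesters at C17 and C23 and a cyanopropyl chain on C12.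
- For it: two rings, two C–C bonds and the C12=C13 enone in one catalytic step, with the C11–C9 chain already in place. On ring count per step it is stronger than the chosen key step, which forms one bond and one ring.
- Against it: in A1 C23 carries two identical ester groups. They must later be told apart relative to C14, which is a diastereotopic-group problem next to an sp2 carbon. C17 needs a mono-decarboxylation, and four esters, a ketone and a nitrile must be handled chemoselectively. Absolute configuration would rest on an asymmetric version of the nickel step that sets only C14.
- In its place the chosen route offers a C23 that is made with differentiated arms and with reagent-controlled absolute configuration; C14 is then set by substrate control.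

**Alternative 2:** The bonds C13–C23 and C5–C6 are cut. In the forward step the alkenyl metal of a ring-C diene adds under copper catalysis to the β-carbon (C23) of a 3-piperidone enone, and the C6 enolate is trapped by a vinyl ketone. This gives the piperidone A2 with both quaternary carbons.
- For it: it is the most convergent plan. Three fragments are joined, ring E is preformed and the vicinal quaternary pair is made directly. On that point it is stronger than the chosen route.
- Against it: both events sit at the steric limit. A hindered alkenyl group must add to a β,β-disubstituted enone, and the resulting fully substituted enolate must undergo a reversible Michael addition to build a second quaternary carbon next to the first. The only stereochemical information is a remote carbinol on the ring-C fragment. Rings B, D and A and the C9 centre all remain to be made.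
- In its place the chosen route makes the two quaternary carbons one at a time, by an intramolecular 1,2-shift and by reaction with the smallest aldehyde. Neither is much affected by crowding, and each has a clear stereochemical rationale.

**Alternative 3:** The C6–C23 bond is cut as a Claisen retron. On heating, a seven-membered cyclic enol ether (O8 linking enol carbon C7 to the C12 carbinol carbon) rearranges. This forms C6–C23, closes carbocyclic ring D, moves the ring-B alkene to C12=C13 and unveils the C7 aldehyde of A3.
- For it: the most hindered bond is formed intramolecularly and stereospecifically, together with ring D and a useful handle. For the C6–C23 bond it is stronger than anything in the chosen route.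
- Against it: the precursor is itself a hard target. It needs a tetrasubstituted C13=C23 alkene in ring B, a fully substituted enol ether of defined geometry inside an oxepine, and C14 and C17 already in place. The ring forces a boat-like transition state. In A3 C9 is still an exocyclic methylene, so C9 and ring E remain open.
- The risk would therefore lie before the key step. The chosen route reaches its key precursor in five routine steps, puts the risk into the key step, and builds the C6–C23 linkage from a C23 that already exists.

Key step: step 6

## Route

Remarks on the chemistry (assumptions):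
- Compounds 6–9 are drawn as the cyclobutane isomer with the hydroxyl cis to the ester, the one expected from attack anti to the ester. The trans isomer reacts in the same way, and the relationship disappears in step 6.
- C17 in 10–12, the carbinol carbon C6 in 24–32 and C6 in 37 are epimer mixtures (no descriptor in their SMILES). They converge in steps 8, 23 and 26.
- From 13 to 42 the ester is drawn in the C17 configuration fixed by the lactone (cis to C24). This is the epimer opposite to the target and is corrected in step 29.
- Alcohol 16 is prepared, not bought.

Step 1
Reactants: 1 2-bromoprop-2-en-1-ol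
Product: 2 (2-bromoprop-2-en-1-yloxy)(tert-butyl)dimethylsilane
Conditions: TBSCl, imidazole, CH2Cl2, 0 °C to rt
Reagents that add atoms: tert-butyldimethylsilyl chloride, CC(C)(C)[Si](C)(C)Cl
Why: Standard silylation of a primary alcohol; the silyl ether masks the hydroxyl during the bromine–lithium exchange of step 2.

Step 2
Reactants: 2 (2-bromoprop-2-en-1-yloxy)(tert-butyl)dimethylsilane; 3 methyl 3-oxocyclobutane-1-carboxylate
Product: 6 methyl 3-hydroxy-3-[3-(tert-butyldimethylsilyloxy)prop-1-en-2-yl]cyclobutane-1-carboxylate, via alkenyllithium 4 (not isolated), via alkenylcerium dichloride 5 (not isolated)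
Conditions: tBuLi (2 equiv), Et2O, −78 °C; CeCl3, THF, −78 °C; then 3, −78 °C
Reagents that add atoms: none
Why: Bromine–lithium exchange and transmetalation give a weakly basic organocerium reagent that should add 1,2 to the strained ketone in preference to the ester and without enolisation. Attack anti to the ester should give mainly the cis hydroxy ester, a relationship that is erased in step 6.

Step 3
Reactants: 6 methyl 3-hydroxy-3-[3-(tert-butyldimethylsilyloxy)prop-1-en-2-yl]cyclobutane-1-carboxylate
Product: 7 methyl 3-hydroxy-3-(3-hydroxyprop-1-en-2-yl)cyclobutane-1-carboxylate
Conditions: Bu4NF, THF, 0 °C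
Reagents that add atoms: none
Why: Fluoride-mediated desilylation frees the primary allylic hydroxyl, which the titanium–tartrate epoxidation needs as its anchor.

Step 4
Reactants: 7 methyl 3-hydroxy-3-(3-hydroxyprop-1-en-2-yl)cyclobutane-1-carboxylate
Product: 8 methyl 3-hydroxy-3-[2-(hydroxymethyl)oxiran-2-yl]cyclobutane-1-carboxylate
Conditions: Ti(OiPr)4 (10 mol %), D-(−)-diethyl tartrate (12 mol %), tBuOOH, 4 Å MS, CH2Cl2, −20 °C
Reagents that add atoms: tert-butyl hydroperoxide, CC(C)(C)OO
Why: Sharpless asymmetric epoxidation of a 2-substituted primary allylic alcohol; the D-(−)-tartrate complex delivers oxygen to the alkene face that gives the oxirane carbon (the future C23) as drawn in 8. That carbon is (R) in 8 and becomes (S) by CIP in 9 only because silylation changes the priorities. Catalytic titanium at low temperature limits Lewis-acid opening of the product.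

Step 5
Reactants: 8 methyl 3-hydroxy-3-[2-(hydroxymethyl)oxiran-2-yl]cyclobutane-1-carboxylate
Product: 9 methyl 3-hydroxy-3-[2-(tert-butyldimethylsilyloxymethyl)oxiran-2-yl]cyclobutane-1-carboxylate
Conditions: TBSCl, imidazole, DMF, 0 °C
Reagents that add atoms: tert-butyldimethylsilyl chloride, CC(C)(C)[Si](C)(C)Cl
Why: The primary hydroxyl is silylated selectively over the hindered tertiary cyclobutanol; this marks the future C6 arm before the ring expansion, so the two arms of C23 are never equivalent.

Step 6
Reactants: 9 methyl 3-hydroxy-3-[2-(tert-butyldimethylsilyloxymethyl)oxiran-2-yl]cyclobutane-1-carboxylate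
Product: 10 methyl 3-(tert-butyldimethylsilyloxymethyl)-3-(hydroxymethyl)-4-oxocyclopentane-1-carboxylate (C17 epimers)
Conditions: BF3·OEt2 (1.1 equiv), CH2Cl2, −78 °C; then aq NaHCO3
Reagents that add atoms: none
Why: BF3 binds the oxirane oxygen and the bond from the tertiary oxirane carbon (C23) to oxygen lengthens; a cyclobutane methylene lying anti-periplanar to that bond shifts from the carbinol carbon (C13) to C23 while the carbinol oxygen pushes in, so the C13 ketone forms as the C22–C23 bond forms. The closest known reaction type is the semipinacol ring expansion of 1-(oxiran-2-yl)cyclobutanols (2,3-epoxy alcohols) to 2-(hydroxymethyl)cyclopentanones. Ring B is closed not by a cyclisation but by a 1,2-carbon shift that enlarges the four-membered ring by one atom, driven by relief of cyclobutane strain and by formation of the carbonyl group. C23 is the only stereocentre that is controlled: it is set by the oxirane configuration of step 4, the migrating carbon entering anti to the departing oxygen (inversion), and both ring methylenes give the same C23 configuration. The two migrations differ in the orientation of the remote ester, so C17 is expected as an epimer mixture, which converges in step 8. The step needs migration to outrun hydride shift from C24, capture by fluoride or by the ether oxygen, and full ionisation; the tertiary C23 is the only carbon that can carry positive charge, the primary C24–O bond stays intact, and a strained ring bond is anti-periplanar in either reactive rotamer. The oxirane oxygen stays on C24 as the free hydroxyl and the silyl ether marks C6, and the weakly basic quench at low temperature avoids silyl migration between the arms.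

Step 7
Reactants: 10 methyl 3-(tert-butyldimethylsilyloxymethyl)-3-(hydroxymethyl)-4-oxocyclopentane-1-carboxylate (C17 epimers)
Product: 11 3-(tert-butyldimethylsilyloxymethyl)-3-(hydroxymethyl)-4-oxocyclopentane-1-carboxylic acid (C17 epimers)
Conditions: Me3SnOH, ClCH2CH2Cl, 80 °C; then 5% aq HCl (work-up)
Reagents that add atoms: trimethyltin hydroxide, C[Sn](C)(C)O
Why: Neutral ester cleavage with the tin hydroxide avoids an alkoxide at C24, which could move the silyl group between the arms (scrambling C23) or trigger retro-aldol loss of C24.

Step 8
Reactants: 11 3-(tert-butyldimethylsilyloxymethyl)-3-(hydroxymethyl)-4-oxocyclopentane-1-carboxylic acid (C17 epimers)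
Product: 13 5-(tert-butyldimethylsilyloxymethyl)-3-oxabicyclo[3.2.1]octane-2,6-dione (bridged keto lactone of ring B), via acyloxypyridinium iodide 12 (not isolated)
Conditions: 2-chloro-1-methylpyridinium iodide, Et3N, CH2Cl2 (0.005 M), reflux
Reagents that add atoms: none
Why: Mukaiyama lactonisation; only the C17 epimer with the carboxyl cis to the C24 hydroxymethyl arm can close the bridged six-membered lactone, and the activated acyl group of the other epimer is epimerised by Et3N (enolisation or ketene formation), so both epimers should converge on 13 at high dilution. The lactone fixes C17, protects O24 and the carboxyl, and blocks the lower face of ring B.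

Step 9
Reactants: 14 prop-2-yn-1-ol; 15 3-bromoprop-1-ene
Product: 16 hex-5-en-2-yn-1-ol
Conditions: CuI (10 mol %), K2CO3, DMF, rt
Reagents that add atoms: none
Why: The copper acetylide formed from the terminal alkyne is allylated at carbon (copper-catalysed sp–sp3 coupling), giving the skipped enynol.

Step 10
Reactants: 16 hex-5-en-2-yn-1-ol
Product: 17 1-bromohex-5-en-2-yne
Conditions: CBr4, PPh3, CH2Cl2, 0 °C
Reagents that add atoms: tetrabromomethane, BrC(Br)(Br)Br
Why: Appel bromination of a primary propargylic alcohol under neutral conditions that do not isomerise the skipped enyne.

Step 11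
Reactants: 13 5-(tert-butyldimethylsilyloxymethyl)-3-oxabicyclo[3.2.1]octane-2,6-dione; 17 1-bromohex-5-en-2-yne
Product: 19 7-exo-(hex-5-en-2-yn-1-yl) derivative of 13, via lithium enolate 18 (not isolated)
Conditions: LiN(iPr)2, THF, −78 °C; then 17, DMPU, −78 to −30 °C
Reagents that add atoms: none
Why: C14 is the only enolisable position (C23 is quaternary, C17 a bridgehead); SN2 alkylation by the propargylic bromide should occur on the exo face of the bicyclo[3.2.1] enolate, anti to the lactone bridge. This sets C14 with C15 on the face of the C6 arm, as in the target.

Step 12
Reactants: 19 7-exo-(hex-5-en-2-yn-1-yl) derivative of 13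
Product: 20 7-exo-(2-oxohex-5-en-1-yl) derivative of 13 (1,4-diketone)
Conditions: Ph3PAuNTf2 (5 mol %), H2O, 1,4-dioxane, 50 °C
Reagents that add atoms: water, O
Why: Gold-catalysed alkyne hydration with carbonyl participation: the C13 ketone oxygen adds to the activated alkyne at C16 (5-exo-dig), so water ends on C16 and the 1,4-diketone forms regioselectively; the terminal alkene is not touched.

Step 13
Reactants: 20 7-exo-(2-oxohex-5-en-1-yl) derivative of 13 (1,4-diketone)
Product: 21 lactone-bridged ring B/C enone (C12=C13 and C16=O) with allyl on C12 and silyl ether on C6
Conditions: KOtBu, tBuOH–THF, rt to 40 °C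
Reagents that add atoms: none
Why: Intramolecular aldol condensation of a 1,4-diketone to a cyclopentenone: the C16 ketone enolises toward C12, which attacks the C13 ketone from the exo face (5-(enolendo)-exo-trig), and E1cB dehydration gives the C12=C13 enone of ring C. No other enolate can close a ring of usable size, and the lactone carbonyl lies on the opposite face, out of reach of a Claisen closure.

Step 14
Reactants: 21 lactone-bridged ring B/C enone with allyl on C12 and silyl ether on C6
Product: 22 primary alcohol (C6–OH) of 21
Conditions: HF·pyridine, THF, 0 °C to rt
Reagents that add atoms: none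
Why: Mildly acidic fluoride cleaves the primary silyl ether and leaves lactone and enone intact; O24 is acylated, so the two arms of C23 stay distinct.

Step 15
Reactants: 22 primary alcohol (C6–OH) of 21
Product: 23 C6 aldehyde
Conditions: Dess–Martin periodinane, NaHCO3, CH2Cl2, rt
Reagents that add atoms: none
Why: Periodinane oxidation of a neopentyl primary alcohol to a non-enolisable aldehyde under neutral conditions.

Step 16
Reactants: 23 C6 aldehyde
Product: 24 C6 vinyl carbinol (both carbinol epimers)
Conditions: CH2=CHBr, CrCl2, NiCl2 (2 mol %), DMF, rt
Reagents that add atoms: vinyl bromide, C=CBr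
Why: Nozaki–Hiyama–Kishi addition; the vinylchromium reagent is selective for the aldehyde, so the enone and lactone carbonyls survive. The new carbinol centre is of no consequence because it is oxidised in step 23.

Step 17
Reactants: 24 C6 vinyl carbinol (both carbinol epimers)
Product: 26 ring B/C/D lactone enone with C6 hydroxyl, via cycloheptadienol 25 (not isolated)
Conditions: second-generation Grubbs catalyst (5 mol %), CH2Cl2 (0.005 M), 40 °C; then H2 (5 atm), 50 °C
Reagents that add atoms: none
Why: Ring-closing metathesis between the vinyl carbinol and the allyl group closes the seven-membered ring D (C9=C10) with loss of ethene; the ruthenium hydride formed under hydrogen then saturates only the new disubstituted alkene, the tetrasubstituted enone alkene being too hindered.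

Step 18
Reactants: 26 ring B/C/D lactone enone with C6 hydroxyl
Product: 27 C16 1,3-dithiolane of 26
Conditions: HSCH2CH2SH, BF3·OEt2, CH2Cl2, 0 °C to rt
Reagents that add atoms: ethane-1,2-dithiol, SCCS
Why: Lewis-acid dithioketalisation converts the C16 carbonyl, which the aldol closure needed and the target lacks, into a dithiolane; with dithiols the conjugated alkene stays at C12=C13.

Step 19
Reactants: 27 C16 1,3-dithiolane of 26
Product: 28 ring B/C/D lactone alcohol with C16 methylene
Conditions: Raney Ni, EtOH, 50 °C
Reagents that add atoms: none
Why: Reductive desulfurisation (Mozingo reduction) turns C16 into a methylene; the tetrasubstituted C12=C13 alkene is too hindered to be hydrogenated and already sits in the most substituted position. After this step C14 can no longer epimerise.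

Step 20
Reactants: 28 ring B/C/D lactone alcohol with C16 methylene
Product: 29 ring B/C/D methyl ester with C24 and C6 hydroxyls
Conditions: NaOMe (0.2 equiv), MeOH, 0 °C; AcOH quench
Reagents that add atoms: methanol, CO
Why: Methoxide-catalysed transesterification opens the strained bridged lactone to the methyl ester and the primary C24 alcohol. No silyl group is left to migrate and the C6 oxygen is a secondary alcohol, so no retro-aldol path exists; the product is used at once to avoid relactonisation.

Step 21
Reactants: 29 ring B/C/D methyl ester with C24 and C6 hydroxyls
Product: 30 C24 aldehyde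
Conditions: TEMPO (20 mol %), PhI(OAc)2, CH2Cl2, rt
Reagents that add atoms: none
Why: Oxoammonium oxidation is selective for the primary alcohol over the hindered secondary one.

Step 22
Reactants: 30 C24 aldehyde
Product: 32 N-Boc-N-methyl amine at C24, via secondary amine 31 (not isolated)
Conditions: MeNH2 (THF), AcOH, NaBH(OAc)3, ClCH2CH2Cl, rt; then Boc2O, Et3N
Reagents that add atoms: methylamine, CN; di-tert-butyl dicarbonate, CC(C)(C)OC(=O)OC(=O)OC(C)(C)C
Why: Reductive amination of the non-enolisable aldehyde installs N25 with its methyl group. The secondary amine is capped in the same flask because the C17 ester is cis to the C24 arm and could otherwise close a lactam.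

Step 23
Reactants: 32 N-Boc-N-methyl amine at C24
Product: 33 ring D ketone (C6=O)
Conditions: Dess–Martin periodinane, CH2Cl2, rt
Reagents that add atoms: none
Why: Oxidation of the secondary alcohol gives the cycloheptanone whose only enolisable α-carbon is C9; both carbinol epimers converge here.

Step 24
Reactants: 33 ring D ketone (C6=O)
Product: 35 ring B/C/D/E amino ketone (C6=O), via ammonium trifluoroacetate 34 (not isolated)
Conditions: CF3CO2H, CH2Cl2, 0 °C; then aq CH2O, AcOH, 70 °C
Reagents that add atoms: formaldehyde, C=O
Why: After Boc cleavage the ammonium salt and formaldehyde give the N-methyl methyleneiminium ion, which is attacked by the enol of the C6 ketone at C9 in a 6-(enolendo)-endo-trig Mannich closure, the second half of a double Mannich piperidone synthesis. C9 can only take the configuration that lets the new ring bridge C23 and C9, and the β-amino ketone cannot revert by elimination because C9 is now a bridgehead.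

Step 25
Reactants: 35 ring B/C/D/E amino ketone (C6=O)
Product: 37 C6 formyl compound (formyl carbon is C5; C6 epimers), via methyl enol ether 36 (not isolated)
Conditions: Ph3P(CH2OMe)Cl, KOtBu, THF–PhMe, 0 to 80 °C; then 2 M HCl, THF, rt
Reagents that add atoms: (methoxymethyl)triphenylphosphonium chloride, COC[P+](c1ccccc1)(c1ccccc1)c1ccccc1.[Cl-]; water, O
Why: Wittig methoxymethylenation of the non-enolisable bridging ketone and acid hydrolysis of the enol ether give the one-carbon homologue. The configuration at C6 does not matter because C6 is enolised in step 26.

Step 26
Reactants: 37 C6 formyl compound (C6 epimers)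
Product: 38 C6-quaternary hydroxymethyl aldehyde
Conditions: aq CH2O, K2CO3, MeOH–THF, 0 °C to rt
Reagents that add atoms: formaldehyde, C=O
Why: Crossed aldol (hydroxymethylation) of the α-branched aldehyde with the smallest electrophile makes quaternary C6 next to quaternary C23. The exocyclic enolate on the one-carbon bridge should be attacked from the cycloheptene side (flanked by sp2 C13 and one axial hydrogen on C10), not from the piperidine side (two axial hydrogens on C24 and C27); this places C7 over ring D and the formyl carbon C5 over ring E, as in the target.

Step 27
Reactants: 38 C6-quaternary hydroxymethyl aldehyde; 39 diethyl (2-oxobutyl)phosphonate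
Product: 40 E-enone (C5=C4–C3(=O)–ethyl)
Conditions: LiCl, iPr2NEt, MeCN, rt to 40 °C
Reagents that add atoms: none
Why: Horner–Wadsworth–Emmons olefination under Masamune–Roush conditions is mild enough for the β-hydroxy aldehyde; it brings in C4 to C1 and gives the E-enone.

Step 28
Reactants: 40 E-enone (C5=C4–C3(=O)–ethyl)
Product: 42 17-epi-target, via hydroxy ketone 41 (not isolated)
Conditions: H2 (1 atm), Pd/C, EtOAc, rt; then TsOH·H2O (1.3 equiv), 4 Å MS, PhMe, 60 °C
Reagents that add atoms: none
Why: Hydrogenation saturates the disubstituted enone alkene while the tetrasubstituted alkene stays. The δ-hydroxy ketone then closes to the cyclic hemiketal (6-exo-trig), and acid-catalysed dehydration gives the endocyclic enol ether of ring A, the more stable isomer; one equivalent of acid is taken up by the amine.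

Step 29
Reactants: 42 17-epi-target
Product: 44 target, via lithium ester enolate 43 (not isolated)
Conditions: LiN(iPr)2, THF, −78 to −40 °C; then 2,6-di-tert-butylphenol, −78 °C
Reagents that add atoms: none
Why: The ester enolate removes the C17 stereocentre, and kinetic protonation by a bulky phenol should come from the less hindered face of ring B (the face of H14 and C24, away from C15 and the quaternary C6). This leaves the ester on the face of C15 and C6, as in the target, and converges any C17 epimer mixture.

## Compound list

1 | 2-bromoprop-2-en-1-ol | OCC(Br)=C | starting material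
2 | (2-bromoprop-2-en-1-yloxy)(tert-butyl)dimethylsilane | C=C(Br)CO[Si](C)(C)C(C)(C)C | intermediate
3 | methyl 3-oxocyclobutane-1-carboxylate | COC(=O)C1CC(=O)C1 | starting material
4 | [3-(tert-butyldimethylsilyloxy)prop-1-en-2-yl]lithium | [Li]C(=C)CO[Si](C)(C)C(C)(C)C | intermediate
5 | [3-(tert-butyldimethylsilyloxy)prop-1-en-2-yl]cerium dichloride | Cl[Ce](Cl)C(=C)CO[Si](C)(C)C(C)(C)C | intermediate
6 | methyl 3-hydroxy-3-[3-(tert-butyldimethylsilyloxy)prop-1-en-2-yl]cyclobutane-1-carboxylate, hydroxyl cis to the ester | O[C@]1(C(=C)CO[Si](C)(C)C(C)(C)C)C[C@H](C(=O)OC)C1 | intermediate
7 | methyl 3-hydroxy-3-(3-hydroxyprop-1-en-2-yl)cyclobutane-1-carboxylate, hydroxyl cis to the ester | O[C@]1(C(=C)CO)C[C@H](C(=O)OC)C1 | intermediate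
8 | methyl 3-hydroxy-3-[2-(hydroxymethyl)oxiran-2-yl]cyclobutane-1-carboxylate, (R) at the oxirane carbon | O[C@]1([C@@]2(CO)CO2)C[C@H](C(=O)OC)C1 | intermediate
9 | methyl 3-hydroxy-3-[2-(tert-butyldimethylsilyloxymethyl)oxiran-2-yl]cyclobutane-1-carboxylate, same spatial arrangement at the oxirane carbon as 8 | O[C@]1([C@@]2(CO[Si](C)(C)C(C)(C)C)CO2)C[C@H](C(=O)OC)C1 | intermediate
10 | methyl 3-(tert-butyldimethylsilyloxymethyl)-3-(hydroxymethyl)-4-oxocyclopentane-1-carboxylate, C23 as in the target, C17 epimers | O=C1CC(C(=O)OC)C[C@@]1(CO[Si](C)(C)C(C)(C)C)CO | intermediate
11 | 3-(tert-butyldimethylsilyloxymethyl)-3-(hydroxymethyl)-4-oxocyclopentane-1-carboxylic acid, C17 epimers | O=C1CC(C(=O)O)C[C@@]1(CO[Si](C)(C)C(C)(C)C)CO | intermediate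
12 | 1-methyl-2-(acyloxy)pyridinium iodide derived from acid 11 | O=C1CC(C(=O)Oc2cccc[n+]2C)C[C@@]1(CO[Si](C)(C)C(C)(C)C)CO.[I-] | intermediate
13 | 5-(tert-butyldimethylsilyloxymethyl)-3-oxabicyclo[3.2.1]octane-2,6-dione (lactone O24–C18; carboxyl carbon cis to C24) | O=C1C[C@@H]2C[C@@]1(CO[Si](C)(C)C(C)(C)C)COC2=O | intermediate
14 | prop-2-yn-1-ol | C#CCO | starting material
15 | 3-bromoprop-1-ene | C=CCBr | starting material
16 | hex-5-en-2-yn-1-ol | OCC#CCC=C | intermediate
17 | 1-bromohex-5-en-2-yne | BrCC#CCC=C | intermediate
18 | lithium enolate of 13 (C13–O–Li, C13=C14) | [Li]OC1=C[C@@H]2C[C@@]1(CO[Si](C)(C)C(C)(C)C)COC2=O | intermediate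
19 | 5-(tert-butyldimethylsilyloxymethyl)-7-(hex-5-en-2-yn-1-yl)-3-oxabicyclo[3.2.1]octane-2,6-dione, side chain exo (anti to the lactone bridge) | O=C1[C@H](CC#CCC=C)[C@@H]2C[C@@]1(CO[Si](C)(C)C(C)(C)C)COC2=O | intermediate
20 | 5-(tert-butyldimethylsilyloxymethyl)-7-(2-oxohex-5-en-1-yl)-3-oxabicyclo[3.2.1]octane-2,6-dione, side chain exo | O=C1[C@H](CC(=O)CCC=C)[C@@H]2C[C@@]1(CO[Si](C)(C)C(C)(C)C)COC2=O | intermediate
21 | lactone-bridged ring B/C enone: C12=C13, C16 ketone, allyl on C12, silyloxymethyl (C6) on C23, lactone O24–C18 | C=CCC1=C2[C@H](CC1=O)[C@@H]3C[C@@]2(CO[Si](C)(C)C(C)(C)C)COC3=O | intermediate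
22 | as 21 with free hydroxymethyl (C6–OH) on C23 | C=CCC1=C2[C@H](CC1=O)[C@@H]3C[C@@]2(CO)COC3=O | intermediate
23 | as 21 with formyl (C6) on C23 | C=CCC1=C2[C@H](CC1=O)[C@@H]3C[C@@]2(C=O)COC3=O | intermediate
24 | as 21 with 1-hydroxyprop-2-en-1-yl (C6 carbinol, C9 vinyl) on C23, carbinol epimers | C=CCC1=C2[C@H](CC1=O)[C@@H]3C[C@@]2(C(O)C=C)COC3=O | intermediate
25 | ring B/C/D lactone enone with C6 hydroxyl and C9=C10 alkene, carbinol epimers | OC1C=CCC2=C3[C@H](CC2=O)[C@@H]4C[C@@]31COC4=O | intermediate
26 | ring B/C/D lactone enone with C6 hydroxyl, ring D saturated at C9–C10, carbinol epimers | OC1CCCC2=C3[C@H](CC2=O)[C@@H]4C[C@@]31COC4=O | intermediate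
27 | C16 spiro-1,3-dithiolane of 26 | OC1CCCC2=C3[C@H](CC25SCCS5)[C@@H]4C[C@@]31COC4=O | intermediate
28 | ring B/C/D lactone alcohol with C16 methylene, carbinol epimers | OC1CCCC2=C3[C@H](CC2)[C@@H]4C[C@@]31COC4=O | intermediate
29 | ring B/C/D methyl ester (C17 cis to C24) with C24 hydroxymethyl and C6 hydroxyl | OC1CCCC2=C3[C@H](CC2)[C@@H](C(=O)OC)C[C@@]31CO | intermediate
30 | as 29 with C24 formyl | OC1CCCC2=C3[C@H](CC2)[C@@H](C(=O)OC)C[C@@]31C=O | intermediate
31 | as 29 with C24 methylaminomethyl | OC1CCCC2=C3[C@H](CC2)[C@@H](C(=O)OC)C[C@@]31CNC | intermediate
32 | as 29 with C24 N-Boc-N-methylaminomethyl | OC1CCCC2=C3[C@H](CC2)[C@@H](C(=O)OC)C[C@@]31CN(C)C(=O)OC(C)(C)C | intermediate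
33 | ring D ketone (C6=O) of 32 | O=C1CCCC2=C3[C@H](CC2)[C@@H](C(=O)OC)C[C@@]31CN(C)C(=O)OC(C)(C)C | intermediate
34 | methylammonium trifluoroacetate from 33 | O=C1CCCC2=C3[C@H](CC2)[C@@H](C(=O)OC)C[C@@]31C[NH2+]C.[O-]C(=O)C(F)(F)F | intermediate
35 | ring B/C/D/E amino ketone: 8-methyl-8-azabicyclo[4.3.1]decenone with C6 ketone, 17-epi ester | O=C1[C@@H]2CCC3=C4[C@H](CC3)[C@@H](C(=O)OC)C[C@@]41CN(C)C2 | intermediate
36 | methyl enol ether C6=CH(OMe) of 35, E/Z mixture | COC=C1[C@@H]2CCC3=C4[C@H](CC3)[C@@H](C(=O)OC)C[C@@]41CN(C)C2 | intermediate
37 | C6 formyl compound (formyl carbon C5), C6 epimers | O=CC1[C@@H]2CCC3=C4[C@H](CC3)[C@@H](C(=O)OC)C[C@@]41CN(C)C2 | intermediate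
38 | C6-quaternary aldehyde: C5 formyl over ring E, C7 hydroxymethyl over ring D | O=C[C@@]1(CO)[C@@H]2CCC3=C4[C@H](CC3)[C@@H](C(=O)OC)C[C@@]41CN(C)C2 | intermediate
39 | diethyl (2-oxobutyl)phosphonate | CCC(=O)CP(=O)(OCC)OCC | starting material
40 | E-enone: C6–CH=CH–C(=O)–ethyl with C7 hydroxymethyl | CCC(=O)/C=C/[C@@]1(CO)[C@@H]2CCC3=C4[C@H](CC3)[C@@H](C(=O)OC)C[C@@]41CN(C)C2 | intermediate
41 | saturated δ-hydroxy ketone: C6–CH2CH2–C(=O)–ethyl with C7 hydroxymethyl | CCC(=O)CC[C@@]1(CO)[C@@H]2CCC3=C4[C@H](CC3)[C@@H](C(=O)OC)C[C@@]41CN(C)C2 | intermediate
42 | 17-epi-target (ester cis to C24) | CCC1=CC[C@@]2(CO1)[C@@H]1CCC3=C4[C@H](CC3)[C@@H](C(=O)OC)C[C@@]42CN(C)C1 | intermediate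
43 | lithium ester enolate of 42 | CCC1=CC[C@@]2(CO1)[C@@H]1CCC3=C4[C@H](CC3)C(=C(OC)O[Li])C[C@@]42CN(C)C1 | intermediate
44 | CNP0159589.3 | CCC1=CC[C@@]2(CO1)[C@@H]1CCC3=C4[C@H](CC3)[C@H](C(=O)OC)C[C@@]42CN(C)C1 | target

## Step count and least certain steps

Total: 29 steps. Longest linear sequence: 27 steps (steps 1–8 and 11–29); steps 9 and 10 prepare bromide 17.

**Step 6 (key step).** The tertiary oxirane carbon ionises easily, so several processes can compete with the concerted shift:
- full ionisation before migration, which would erode the inversion at C23;
- capture of the cation by fluoride or by the C6 ether oxygen;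
- a hydride shift from C24 to give an aldehyde;
- retro-aldol loss of C24 from the boron-bound aldolate;
- silyl migration between the arms during work-up.

The fallback changes the rearrangement from a stoichiometric Lewis acid acting on the free hydroxy epoxide to a catalytic silyl-transfer rearrangement of a bis-silyl ether, in which no free aldol is ever present. It sets out from 9. The tertiary hydroxyl is silylated with N-(trimethylsilyl)imidazole to the trimethylsilyl ether F1. Catalytic TMSOTf in CH2Cl2 at −78 °C triggers the same 1,2-shift, with the silyl group passing to the C24 oxygen, to give the bis-silyl keto ester F2. The primary trimethylsilyl ether is then cleaved with citric acid in methanol, and the route is rejoined at 10.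

**Step 4.** Two things can go wrong. The 1,3-diol can chelate titanium and lower the face selectivity. The Lewis acid can also start ring expansion of 8 before the arms are differentiated; that would give a bis(hydroxymethyl) ketone in which C23 is no longer a stereocentre. The fallback changes the directing group and leaves the primary oxygen silylated. It sets out from 6 and uses a tertiary-hydroxyl-directed asymmetric epoxidation with Hf(OtBu)4, a chiral bishydroxamic acid ligand (enantiomer chosen for the configuration of 9) and cumene hydroperoxide. It comes back at 9 directly, without any new compound.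

**Step 8.** The activated acid whose carboxyl is trans to C24 may epimerise too slowly and be consumed by intermolecular esterification instead of converging on the lactone. The fallback separates lactonisation from epimerisation. It sets out from 10.
- Heating 10 with pyridinium p-toluenesulfonate in toluene lactonises only the cis epimer, to 13.
- The recovered trans epimer is silylated with Et3SiCl and imidazole to the triethylsilyl ether F3.
- F3 is equilibrated at C17 with NaOMe in methanol. With no free hydroxyl present, neither silyl migration nor retro-aldol is possible.
- The triethylsilyl group is removed selectively with pyridinium p-toluenesulfonate in methanol, and the material is cycled through the same lactonisation.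

The fallback comes back at 13.

**Step 25.** The ketone is flanked by a quaternary carbon and a bridgehead and may not react with the bulky ylide; on heating, the ylide may instead be acylated by the methyl ester. The fallback sets out from 35.
- Methylenation with the smaller and more reactive Ph3P=CH2 gives the exocyclic alkene F4.
- Hydroboration with 9-BBN and oxidation with NaBO3 give the primary alcohol F5.
- Oxidation with SO3·pyridine, DMSO and iPr2NEt gives the aldehyde.

The fallback comes back at 37.

**Step 26.** The facial preference at the bridge carbon rests on a steric argument only. The electrophile may approach from the piperidine side, or retro-aldol equilibration may level the selectivity. In the first case the fallback introduces the two substituents of C6 in the opposite order, so that the same face preference gives the right epimer. It sets out from 37, and the formyl carbon is now taken as C7. A Michael addition of the aldehyde to ethyl vinyl ketone (catalytic DBU) gives the keto aldehyde F6. NaBH(OAc)3 then reduces the aldehyde in the presence of the ketone to the hydroxy ketone. The fallback comes back at 41, which is dehydrated as in step 28.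

**Step 29.** The α-hydrogen at C17 lies on the crowded face and may be removed slowly, and the protonation may not be selective enough. The fallback replaces the enolate by a ketene. It sets out from 42. Me3SnOH cleaves the ester to the carboxylic acid F7. 2-Chloro-1-methylpyridinium iodide and Et3N convert F7 into the ketene, and methanol adds to it. The resulting ester enol is protonated at C17 from the open face. The fallback comes back at 44.

## Further compounds

F1 | step 6 | methyl 3-[2-(tert-butyldimethylsilyloxymethyl)oxiran-2-yl]-3-(trimethylsilyloxy)cyclobutane-1-carboxylate | C[Si](C)(C)O[C@]1([C@@]2(CO[Si](C)(C)C(C)(C)C)CO2)C[C@H](C(=O)OC)C1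
F2 | step 6 | methyl 3-(tert-butyldimethylsilyloxymethyl)-4-oxo-3-(trimethylsilyloxymethyl)cyclopentane-1-carboxylate, C17 epimers | O=C1CC(C(=O)OC)C[C@@]1(CO[Si](C)(C)C(C)(C)C)CO[Si](C)(C)C
F0 | step 4 | none | none
F3 | step 8 | methyl 3-(tert-butyldimethylsilyloxymethyl)-4-oxo-3-(triethylsilyloxymethyl)cyclopentane-1-carboxylate, C17 epimers | O=C1CC(C(=O)OC)C[C@@]1(CO[Si](C)(C)C(C)(C)C)CO[Si](CC)(CC)CC
F4 | step 25 | C6 methylidene analogue of 35 | C=C1[C@@H]2CCC3=C4[C@H](CC3)[C@@H](C(=O)OC)C[C@@]41CN(C)C2
F5 | step 25 | C6 hydroxymethyl compound (C6 epimers) | OCC1[C@@H]2CCC3=C4[C@H](CC3)[C@@H](C(=O)OC)C[C@@]41CN(C)C2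
F6 | step 26 | C6-quaternary keto aldehyde: C7 formyl over ring D, 3-oxopentyl chain over ring E | CCC(=O)CC[C@@]1(C=O)[C@@H]2CCC3=C4[C@H](CC3)[C@@H](C(=O)OC)C[C@@]41CN(C)C2
F7 | step 29 | carboxylic acid of 42 | CCC1=CC[C@@]2(CO1)[C@@H]1CCC3=C4[C@H](CC3)[C@@H](C(=O)O)C[C@@]42CN(C)C1
A1 | alternative 1 | bicyclo[3.3.0]octenone tetraester nitrile (rings B and C; geminal diesters at C17 and C23; cyanopropyl chain on C12) | N#CCCCC1=C2[C@H](CC1=O)C(C(=O)OC)(C(=O)OC)CC2(C(=O)OC)C(=O)OC
A2 | alternative 2 | 3-piperidone with adjacent quaternary C6 and C23 carrying the ring-C diene | CCC(=O)CC[C@@]2(COCc5ccccc5)C(=O)CN(C)C[C@]2(CCC(=O)OC)C3=C(C=C)CC[C@H]3O[Si](C)(C)C(C)(C)C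
A3 | alternative 3 | ring-D aldehyde with quaternary C6 and C23 (rings B, C and D) | CCC1(OCCO1)CC[C@@]2(C=O)C(=C)CCC3=C4[C@H](CC3)[C@H](C(=O)OC)C[C@@]42CN(C)C(=O)OC(C)(C)C
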